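The numbers in the tables were computed from invented constants.

Take the turnover as the unit: one left-handed substrate consumed per catalyst charged as precatalyst.

| setting | teal | ochre | red | flask |
|---|---|---|---|---|
| left-handed substrate | 0.34 M | 0.75 M | 0.50 M | 0.50 M |
| right-handed substrate | 0.34 M | 0.75 M | 0.50 M | 0.50 M |
| gas | 150 mM (held) | 150 mM (held) | 150 mM (held) | 150 mM (held) |
| precatalyst | 1 mM | 1 mM | 1.5 mM | 1.0 mM |
| remark | run made earlier | run made earlier | run made earlier |  |
| time |  |  |  | 50 min |

- teal (time / min: right-handed substrate / %, left-handed substrate / %): 6.00: 51.4, 24.6; 12.0: 48.5, 2.5; 15.0: 46.8, 0.4; 25.0: 45.1, 0.8; 30.0: 42.2, 0; 40.0: 40.2, 0.2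
- ochre (time / min: right-handed substrate / %, left-handed substrate / %): 6.00: 50.6, 35.6; 12.0: 47.4, 18.3; 15.0: 49.5, 12.4; 25.0: 46.1, 0; 30.0: 45.9, 0; 40.0: 43.5, 0
- red (time / min: right-handed substrate / %, left-handed substrate / %): 3.00: 48.9, 40.4; 6.00: 50.8, 29.4; 12.0: 50.6, 6.3; 20.0: 46.0, 0; 40.0: 39.1, 0.3

(scatter of a reading: 1 percentage point)

- whether the excess of right-handed substrate over left-handed substrate among what is left of the two reaches 99% by 50 min (no / yes)
- the highest excess of right-handed substrate over left-handed substrate among what is left of the two up to 50 min

- free catalyst is single-handed; left-handed substrate and right-handed substrate are mirror images of each other, charged as a racemate, each of them at the stated concentration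
- at the start none of the gas is in solution

Reckon the flask first:

N = c(left-handed substrate) / c(precatalyst) = 500

This count of turnovers each charged catalyst must make to clear the left-handed substrate is the turnover demand.

Apply it as a bench rule among runs at the same precatalyst, 1.0 mM, as in teal, ochre and the flask. The teal demand is 340, and teal read 0.4% left-handed substrate at 15.0 min. The ochre demand is 750, and ochre read 0% at 25.0 min. The flask asks 0.667 of the ochre demand, so my reckoning expects its left-handed column to vanish between 15.0 min and 25.0 min.

Then find the border. The red run, at 1.5 mM precatalyst, breaks the rule: its demand of 333 is lower than teal's, yet at 12.0 min red read 6.3% left-handed substrate, more than teal's 2.5% at 12.0 min. So do not carry the demand across different precatalyst charges. The excess wanted, 99%, requires: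

c(left-handed substrate) / c(right-handed substrate) = (one − excess) / (one + excess) = 0.503%

Beside a right-handed reading like teal's 46.8%, that means a left-handed reading of 0.235%, against a scatter of 1 percentage point. Past this border, do not expect the readings to show the excess.

The forecast says yes, with a top of 99.9%: “The excess should pass 99 % at around 17–20 min and approach 100 %.” That window lies inside my bracket.

The flask gives yes, with a top of 100%.

    coupling partner + free catalyst + left-handed substrate → free catalyst + left-handed product (k = 22000 L² mol⁻² min⁻¹)
    coupling partner + free catalyst + right-handed substrate → free catalyst + right-handed product (k = 140 L² mol⁻² min⁻¹)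
    gas ⇌ coupling partner, rate k3*(csat - [coupling partner]) (kL = 0.310 min⁻¹)
    coupling partner + precatalyst → free catalyst + spent reagent (k = 2.10 L mol⁻¹ min⁻¹)
    coupling partner + free catalyst → spent catalyst (k = 0.580 L mol⁻¹ min⁻¹)

In the flask at 9.73 min, the left-handed step (selectivity factor 157) uses coupling partner 49 times as fast as the right-handed step, and the half-life of right-handed substrate by its step, 8.1 h, is longer than the 50 min allowed. The flask's excess passes 99% at 17.1 min with 48.3% right-handed substrate left, its demand of 500 turnovers stands met at 25.0 min with left-handed product at 50.0%, and at 50.0 min another 100 turnovers per catalyst charged sit in right-handed product.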